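The numbers of this flask are invented; the rest is arithmetic.

The constants of the round through catalyst intermediate A give a ratio of catalyst intermediate A to free catalyst at balance in this flask.

    second substrate + free catalyst ⇌ catalyst intermediate B (K1 = 0.64 L mol⁻¹, k1 = 0.026 L mol⁻¹ s⁻¹)
    catalyst intermediate B → free catalyst + second product (k2 = 0.012 s⁻¹)
    2 starting material → self-condensation product (k3 = 0.0012 L mol⁻¹ s⁻¹)
    catalyst intermediate A → free catalyst + target (k4 = 0.0044 s⁻¹)
    starting material + free catalyst ⇌ catalyst intermediate A (K5 = 3.6 L mol⁻¹, k5 = 0.037 L mol⁻¹ s⁻¹)
    2 catalyst intermediate B ⇌ resting dimer, settled at all times (K6 = 7.4 L mol⁻¹)

starting material 0.40 M; second substrate 0.800 M; free catalyst 40 mM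

* the form that holds most of the catalyst when 5.0% of the starting material are converted (catalyst intermediate B / free catalyst / resting dimer / catalyst intermediate A)
* its share of the catalyst then

- percent here means starting material units held: one self-condensation product counts as two
- a step written with two of one species runs at k times the square of its concentration and takes two of it each time
- a form made of two catalysts counts as two
- what is bound to the catalyst counts as converted
- charge of starting material (flask): 0.40 M

What holds catalyst intermediate A at balance? It is made from free catalyst at 0.89 min⁻¹ per free catalyst at the charge. It is lost, by falling back and by giving target, at 0.881 min⁻¹ per intermediate. Setting the two equal gives c(catalyst intermediate A)/c(free catalyst) as the first over the second. I call this the holding ratio, 1.01 at the charge. Later it is this value times the fraction of starting material left.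

And the free share at that balance? Intermediate B has its own ratio, 0.395. Setting the dimer aside and taking both ratios at the charge, free catalyst would fall to 41.6%.

Does the flask get there by 5.0% conversion? Starting material goes at first at 0.0586 M min⁻¹, so at that first rate the mark comes after about 0.342 min. Catalyst intermediate A nears balance with a time of 0.565 min, and the estimated mark comes sooner than that, so I expect this flask to be still short of balance.

Then what share do you commit to? Free catalyst starts at full share and drains at first at 2.14 min⁻¹. So I take its excess over balance to decay at 3.66 min⁻¹, which leaves 28.7% of the excess at the estimated mark. That gives free catalyst as the resting state, with 58.3%.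

The forecast also names free catalyst, at 56%, lower than mine, and places the mark “before the catalyst has relaxed to its steady state”.

The simulation gives free catalyst at 55.7%. The flask reaches the mark at 0.463 min, when catalyst intermediate A holds 23.0%. The reading of catalyst intermediate A over free catalyst is 0.414, against a holding ratio of 0.959 for the starting material left then. After 10.0 min, with 56.5% of the starting material left, the holding ratio is 0.571 and the reading 0.590. After 20.0 min, with 37.9% left, the holding ratio is 0.383 and the reading 0.394.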